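The trans pair C8/C9 of the nine-membered ring carries an alkenyl-type carbon (C11, on C8) and a carboxyl-level carbon (C10, on C9), which is the retron of an ester-enolate Claisen rearrangement, so the route rests on disconnecting C8–C9. In one operation the silyl ketene acetal of a 13-membered allylic lactone forms C8–C9, breaks O–C12, contracts the ring to the cyclononene, transfers chirality from C12 to C8 and sets C9. The precursor is the 13-membered lactone of the C10 acid on an (S)-C12 carbinol, with E C8=C11, Z C3=C4, the C1 methylene, a C5 silyl ether and a protected C11 hydroxymethyl arm.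

Key step: step 17

Numbering used throughout: C1 (C=CH2) to C9 are the carbocycle, C10 is the OCH2 of the oxolane (tetrahydrofuran) ring, C11 its quaternary ether carbon, C12–C15 the side chain.
Remark 1: by the CIP rules the alkene made in step 17 is Z (C8 and C13 are trans, but the oxygenated CH2 on C11 outranks C8); the lactone alkene C8=C11 is E.
Remark 2 (assumption): (S)-linalool, 4-methyl hydrogen itaconate, ethyl 2-(diethoxyphosphoryl)acrylate, the Ohira–Bestmann reagent and the allylborane of step 13 are taken as purchased.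
Remark 3: the lactone keeps a triethylsilyl ether at C5 and a 4-methoxybenzyl (PMB) ether on the C11 arm, since neither offers an enolisable ester to compete in step 17. The Z C3=C4 alkene is made by alkyne semi-hydrogenation, and C12 is set by reagent-controlled allylation.

Step 1
Reactants: 1 (S)-linalool
Product: 2 (S)-linalool triethylsilyl ether
Conditions: Et3SiOTf, 2,6-lutidine, CH2Cl2, −78 to 0 °C
Reagents that add atoms: triethylsilyl trifluoromethanesulfonate, CC[Si](CC)(CC)OS(=O)(=O)C(F)(F)F
Why: Silyl triflate with 2,6-lutidine silylates the hindered tertiary allylic alcohol (O-silylation) and leaves the C5 stereocentre, taken from the chiral pool, untouched.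

Step 2
Reactants: 2 (S)-linalool triethylsilyl ether
Product: 3 6,7-epoxy-(S)-linalool triethylsilyl ether (both epoxide epimers)
Conditions: mCPBA, NaHCO3, CH2Cl2, 0 °C
Reagents that add atoms: 3-chloroperoxybenzoic acid, OOC(=O)c1cccc(Cl)c1
Why: Prilezhaev epoxidation is far faster at the electron-rich trisubstituted alkene than at the hindered vinyl group, which masks the future C8 aldehyde; the new epoxide centre needs no control because step 5 destroys it.

Step 3
Reactants: 3 6,7-epoxy-(S)-linalool triethylsilyl ether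
Product: 5 (S)-4-(3,3-dimethyloxiran-2-yl)-2-methyl-2-(triethylsilyloxy)butanal, via secondary ozonide 4 (not isolated)
Conditions: O3, CH2Cl2, −78 °C; then PPh3, −78 to 25 °C
Reagents that add atoms: ozone, [O-][O+]=O
Why: Ozonolysis with reductive work-up cleaves the only remaining alkene to the C4 aldehyde, which has no α-hydrogen and cannot epimerise at C5.

Step 4
Reactants: 5 (S)-4-(3,3-dimethyloxiran-2-yl)-2-methyl-2-(triethylsilyloxy)butanal
Product: 6 (S)-triethyl[5-(3,3-dimethyloxiran-2-yl)-3-methylpent-1-yn-3-yloxy]silane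
Conditions: MeC(O)C(N2)P(O)(OMe)2, K2CO3, MeOH, 0 to 25 °C
Reagents that add atoms: dimethyl (1-diazo-2-oxopropyl)phosphonate, CC(=O)C(=[N+]=[N-])P(=O)(OC)OC
Why: Ohira–Bestmann (Seyferth–Gilbert) homologation turns the non-enolisable aldehyde into the terminal alkyne C3≡C4 under mild carbonate conditions that the epoxide and the tertiary silyl ether tolerate.

Step 5
Reactants: 6 (S)-triethyl[5-(3,3-dimethyloxiran-2-yl)-3-methylpent-1-yn-3-yloxy]silane
Product: 7 (S)-4-methyl-4-(triethylsilyloxy)hex-5-ynal
Conditions: H5IO6, THF/H2O, 0 °C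
Reagents that add atoms: none
Why: Periodic acid opens the epoxide to the glycol and cleaves it in the same operation (Malaprade-type glycol cleavage), releasing the C8 aldehyde while the alkyne is inert.

Step 6
Reactants: 7 (S)-4-methyl-4-(triethylsilyloxy)hex-5-ynal; 8 ethyl 2-(diethoxyphosphoryl)acrylate; 9 4-methoxybenzyl alcohol
Product: 11 ethyl (2E,6S)-2-[(4-methoxybenzyloxy)methyl]-6-methyl-6-(triethylsilyloxy)oct-2-en-7-ynoate, via sodium phosphonate carbanion 10 (not isolated)
Conditions: 9, NaH, THF, 0 °C; 8, 0 °C; then 7, 0 to 25 °C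
Reagents that add atoms: none
Why: Oxa-Michael addition of the alkoxide to the phosphonoacrylate gives carbanion 10, whose Horner–Wadsworth–Emmons reaction with the unbranched aldehyde should favour the E ester (C7 trans to the ester carbon C12 and cis to the CH2O arm), the geometry the later [3,3] shift needs.

Step 7
Reactants: 11 ethyl (2E,6S)-2-[(4-methoxybenzyloxy)methyl]-6-methyl-6-(triethylsilyloxy)oct-2-en-7-ynoate
Product: 12 (2Z,6S)-2-[(4-methoxybenzyloxy)methyl]-6-methyl-6-(triethylsilyloxy)oct-2-en-7-yn-1-ol
Conditions: iBu2AlH, CH2Cl2, −78 °C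
Reagents that add atoms: none
Why: iBu2AlH reduces the conjugated ester to the allylic alcohol by 1,2-hydride delivery at low temperature without touching the alkyne, the ethers or the alkene geometry (the descriptor changes to Z only because of the CIP ranking).

Step 8
Reactants: 13 4-methyl hydrogen itaconate
Product: 15 methyl 3-(hydroxymethyl)but-3-enoate, via mixed carbonic anhydride 14 (not isolated)
Conditions: ClCO2Et, N-methylmorpholine, THF, −15 °C; then NaBH4, H2O, 0 °C
Reagents that add atoms: none
Why: Activation of the conjugated acid as a mixed carbonic anhydride followed by borohydride reduces it chemoselectively next to the methyl ester; the hydroxy ester is used at once so that it does not lactonise.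

Step 9
Reactants: 15 methyl 3-(hydroxymethyl)but-3-enoate
Product: 16 methyl 3-(bromomethyl)but-3-enoate
Conditions: CBr4, PPh3, CH2Cl2, 0 °C
Reagents that add atoms: carbon tetrabromide, BrC(Br)(Br)Br
Why: Appel bromination converts the primary allylic alcohol into the bromide under neutral conditions, and because the allyl unit is symmetric about C1 an allylic shift would give the same compound.

Step 10
Reactants: 12 (2Z,6S)-2-[(4-methoxybenzyloxy)methyl]-6-methyl-6-(triethylsilyloxy)oct-2-en-7-yn-1-ol; 16 methyl 3-(bromomethyl)but-3-enoate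
Product: 17 methyl (7S,10Z)-12-hydroxy-11-[(4-methoxybenzyloxy)methyl]-7-methyl-3-methylidene-7-(triethylsilyloxy)dodec-10-en-5-ynoate
Conditions: CuI, K2CO3, Bu4NI (cat.), DMF, 25 °C
Reagents that add atoms: none
Why: The copper acetylide formed under carbonate conditions is alkylated by the allylic bromide (copper-mediated alkyne–allyl halide coupling), giving the skipped enyne C2–C3≡C4 without affecting the free allylic alcohol.

Step 11
Reactants: 17 methyl (7S,10Z)-12-hydroxy-11-[(4-methoxybenzyloxy)methyl]-7-methyl-3-methylidene-7-(triethylsilyloxy)dodec-10-en-5-ynoate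
Product: 18 methyl (5Z,7S,10Z)-12-hydroxy-11-[(4-methoxybenzyloxy)methyl]-7-methyl-3-methylidene-7-(triethylsilyloxy)dodeca-5,10-dienoate
Conditions: H2 (1 atm), Pd on CaCO3 poisoned with Pb(OAc)2 (Lindlar catalyst), quinoline, EtOAc, 25 °C
Reagents that add atoms: none
Why: Lindlar semi-hydrogenation adds hydrogen syn to the alkyne and stops at the alkene, which sets the Z C3=C4 geometry while the other alkenes are not reduced on the poisoned catalyst.

Step 12
Reactants: 18 methyl (5Z,7S,10Z)-12-hydroxy-11-[(4-methoxybenzyloxy)methyl]-7-methyl-3-methylidene-7-(triethylsilyloxy)dodeca-5,10-dienoate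
Product: 19 methyl (5Z,7S,10E)-11-formyl-12-(4-methoxybenzyloxy)-7-methyl-3-methylidene-7-(triethylsilyloxy)dodeca-5,10-dienoate
Conditions: MnO2, CH2Cl2, 25 °C
Reagents that add atoms: none
Why: MnO2 oxidises only the allylic primary alcohol, giving the enal with retention of the C8=C11 geometry.

Step 13
Reactants: 19 methyl (5Z,7S,10E)-11-formyl-12-(4-methoxybenzyloxy)-7-methyl-3-methylidene-7-(triethylsilyloxy)dodeca-5,10-dienoate
Product: 20 methyl (5Z,7S,10E,12S)-12-hydroxy-11-[(4-methoxybenzyloxy)methyl]-7-methyl-3-methylidene-7-(triethylsilyloxy)pentadeca-5,10,14-trienoate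
Conditions: Ipc2B(CH2CH=CH2) [from Ipc2BOMe, single enantiomer as required for (S)-C12], Et2O, −78 °C; then NaBO3·4H2O, THF/H2O, 25 °C
Reagents that add atoms: B-allyldiisopinocampheylborane, C=CCB(C1CC2CC(C2(C)C)C1C)C1CC2CC(C2(C)C)C1C (constitution)
Why: Brown allylation through a closed chair transition state adds the allyl group to the Si face of the enal under reagent control (the face being chosen by the borane enantiomer), which should set (S)-C12; α-substituted E-enals are standard substrates.

Step 14
Reactants: 20 methyl (5Z,7S,10E,12S)-12-hydroxy-11-[(4-methoxybenzyloxy)methyl]-7-methyl-3-methylidene-7-(triethylsilyloxy)pentadeca-5,10,14-trienoate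
Product: 21 methyl (5Z,7S,10E,12S)-12-hydroxy-11-[(4-methoxybenzyloxy)methyl]-7,15-dimethyl-3-methylidene-7-(triethylsilyloxy)hexadeca-5,10,14-trienoate
Conditions: second-generation Grubbs catalyst (5 mol%), 2-methyl-2-butene/CH2Cl2, 25 °C
Reagents that add atoms: 2-methyl-2-butene, CC=C(C)C
Why: Cross-metathesis of the terminal alkene with excess 2-methyl-2-butene exchanges the CH2 terminus for an isopropylidene group (prenyl synthesis), while the 1,1-disubstituted, trisubstituted and hindered Z alkenes react much more slowly.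

Step 15
Reactants: 21 methyl (5Z,7S,10E,12S)-12-hydroxy-11-[(4-methoxybenzyloxy)methyl]-7,15-dimethyl-3-methylidene-7-(triethylsilyloxy)hexadeca-5,10,14-trienoate
Product: 22 (5Z,7S,10E,12S)-12-hydroxy-11-[(4-methoxybenzyloxy)methyl]-7,15-dimethyl-3-methylidene-7-(triethylsilyloxy)hexadeca-5,10,14-trienoic acid (seco acid)
Conditions: LiOH, THF/H2O, 0 °C; then 1 M HCl to pH 4
Reagents that add atoms: lithium hydroxide, [Li+].[OH-]
Why: Saponification with LiOH at 0 °C is a plain acyl substitution that is faster than base-induced migration of the C1 methylene into conjugation.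

Step 16
Reactants: 22 seco acid
Product: 23 (6Z,8S,11E,13S)-12-[(4-methoxybenzyloxy)methyl]-8-methyl-4-methylidene-13-(3-methylbut-2-enyl)-8-(triethylsilyloxy)oxacyclotrideca-6,11-dien-2-one (13-membered lactone)
Conditions: 2-methyl-6-nitrobenzoic anhydride (MNBA), DMAP, CH2Cl2, 25 °C, slow addition (1 mM)
Reagents that add atoms: none
Why: Shiina macrolactonisation activates the acid as a mixed anhydride and, under high dilution, acylates the only free hydroxyl (C12) with retention at C12 to close the 13-membered ring, which three ring alkenes preorganise.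

Step 17
Reactants: 23 13-membered lactone
Product: 26 trans-(8S,9R) nine-membered-ring acid, via silyl ketene acetal 24 (not isolated), via trimethylsilyl ester 25 (not isolated)
Conditions: LiN(iPr)2, Me3SiCl/Et3N, THF/DMPU, −78 °C; then 25 to 65 °C; then 1 M HCl, 0 °C
Reagents that add atoms: none
Why: Deprotonation at C9 and O-silylation give silyl ketene acetal 24, whose array C9=C10–O–C12–C11=C8 undergoes a concerted suprafacial [3,3]-sigmatropic shift (Ireland–Claisen rearrangement) to silyl ester 25, hydrolysed on work-up. The closest known reaction type is the ester-enolate Claisen ring contraction of macrocyclic allylic lactones to 2-alkenylcycloalkanecarboxylic acids. The nine-membered carbocycle is closed not end to end but transannularly, by C8–C9 bond formation inside the 13-membered ring through a six-membered transition state bridged by C1–C7 (ring contraction by four atoms). C8 is controlled by the (S)-C12 carbinol and the E C8=C11 alkene (suprafacial 1,3-chirality transfer with C13 pseudo-equatorial, which also places C8 and C13 trans on the new alkene), and C9 by the ketene acetal geometry, the Z acetal (C1 cis to OSi, favoured by DMPU) giving the trans acid through the chair. The step needs the trans C8/C9 relation: the Z-acetal/chair and E-acetal/boat pairings both deliver it, and only the crossed pairings would give the C9 epimer. The amide base at −78 °C with in-flask silylation leaves the tertiary silyl ether, the PMB ether and the skipped dienes untouched and prevents ketene loss from the lithium enolate.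

Step 18
Reactants: 26 trans-(8S,9R) nine-membered-ring acid
Product: 27 C10 primary alcohol
Conditions: LiAlH4, Et2O, 0 °C
Reagents that add atoms: none
Why: LiAlH4 reduces the carboxylic acid (as its carboxylate, so C9 is not exposed to epimerisation) to the C10 alcohol without affecting the isolated alkenes, the PMB ether or the tertiary silyl ether.

Step 19
Reactants: 27 C10 primary alcohol
Product: 28 C10/C11-arm diol
Conditions: DDQ, CH2Cl2/pH 7 phosphate buffer, 0 °C
Reagents that add atoms: none
Why: DDQ removes the PMB ether by benzylic hydride abstraction and hydrolysis of the oxocarbenium ion under buffered conditions, freeing the allylic alcohol that directs the next step.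

Step 20
Reactants: 28 C10/C11-arm diol
Product: 30 (8S,9R,11R,12R)-oxolane diol, via epoxy diol 29 (not isolated)
Conditions: Ti(OiPr)4 (20 mol%), L-(+)-diethyl tartrate (24 mol%), tBuOOH, 4 Å molecular sieves, CH2Cl2, −20 °C; then (+)-camphor-10-sulfonic acid (cat.), 0 °C
Reagents that add atoms: tert-butyl hydroperoxide, CC(C)(C)OO
Why: Sharpless asymmetric epoxidation of the primary allylic alcohol with L-(+)-tartrate (the sense that takes nerol to its (2S,3R)-epoxide) should give the (11S,12R)-epoxide 29, and acid-catalysed 5-exo opening by the C10 hydroxyl at the tertiary carbon C11 with inversion sets (R)-C11 of the oxolane ring.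

Step 21
Reactants: 30 (8S,9R,11R,12R)-oxolane diol
Product: 31 C11-CH2 stearate with free (12R)-hydroxyl
Conditions: stearoyl chloride (1.05 equiv), 2,4,6-collidine, CH2Cl2, −20 to 0 °C
Reagents that add atoms: stearoyl chloride, CCCCCCCCCCCCCCCCCC(=O)Cl
Why: The primary hydroxyl is acylated by the acid chloride faster than the more hindered secondary C12 hydroxyl (selective O-acylation at low temperature with a slight excess of reagent).

Step 22
Reactants: 31 C11-CH2 stearate with free (12R)-hydroxyl
Product: 32 C5 triethylsilyl ether of the target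
Conditions: Ph2S[OC(CF3)2Ph]2 (Martin sulfurane), CH2Cl2, 0 to 25 °C
Reagents that add atoms: none
Why: Martin sulfurane dehydrates the secondary alcohol by anti elimination; only C13 carries β-hydrogens (C11 is quaternary) and they are allylic, so the conjugated E C12=C13 diene is the only alkene expected.

Step 23
Reactants: 32 C5 triethylsilyl ether of the target
Product: 33 CNP0274030.1 (target)
Conditions: HF·pyridine, pyridine, THF, 0 to 25 °C
Reagents that add atoms: none
Why: Fluoride cleaves the tertiary triethylsilyl ether (desilylation) under pyridine-buffered conditions that spare the ester, the diene and the tertiary allylic alcohol that is released.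

Compound list
1 | (S)-linalool, (3S)-3,7-dimethylocta-1,6-dien-3-ol | C=C[C@@](C)(O)CCC=C(C)C | starting material
2 | (S)-linalool triethylsilyl ether | C=C[C@@](C)(O[Si](CC)(CC)CC)CCC=C(C)C | intermediate
3 | 6,7-epoxy-(S)-linalool triethylsilyl ether (C5 S; epoxide carbon as both epimers) | C=C[C@@](C)(O[Si](CC)(CC)CC)CCC1OC1(C)C | intermediate
4 | secondary ozonide (1,2,4-trioxolane) of 3 at the former vinyl group | C1(OCOO1)[C@@](C)(O[Si](CC)(CC)CC)CCC1OC1(C)C | intermediate (not isolated)
5 | (S)-4-(3,3-dimethyloxiran-2-yl)-2-methyl-2-(triethylsilyloxy)butanal | O=C[C@@](C)(O[Si](CC)(CC)CC)CCC1OC1(C)C | intermediate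
6 | (S)-triethyl[5-(3,3-dimethyloxiran-2-yl)-3-methylpent-1-yn-3-yloxy]silane | C#C[C@@](C)(O[Si](CC)(CC)CC)CCC1OC1(C)C | intermediate
7 | (S)-4-methyl-4-(triethylsilyloxy)hex-5-ynal | C#C[C@@](C)(O[Si](CC)(CC)CC)CCC=O | intermediate
8 | ethyl 2-(diethoxyphosphoryl)acrylate | C=C(C(=O)OCC)P(=O)(OCC)OCC | starting material
9 | 4-methoxybenzyl alcohol | COc1ccc(CO)cc1 | starting material
10 | sodium salt of the carbanion of ethyl 2-(diethoxyphosphoryl)-3-(4-methoxybenzyloxy)propanoate | [Na+].CCOC(=O)[C-](COCc1ccc(OC)cc1)P(=O)(OCC)OCC | intermediate (not isolated)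
11 | ethyl (2E,6S)-2-[(4-methoxybenzyloxy)methyl]-6-methyl-6-(triethylsilyloxy)oct-2-en-7-ynoate | C#C[C@@](C)(O[Si](CC)(CC)CC)CC/C=C(\COCc1ccc(OC)cc1)C(=O)OCC | intermediate
12 | (2Z,6S)-2-[(4-methoxybenzyloxy)methyl]-6-methyl-6-(triethylsilyloxy)oct-2-en-7-yn-1-ol | C#C[C@@](C)(O[Si](CC)(CC)CC)CC/C=C(\COCc1ccc(OC)cc1)CO | intermediate
13 | 4-methyl hydrogen itaconate (4-methoxy-2-methylidene-4-oxobutanoic acid) | C=C(CC(=O)OC)C(=O)O | starting material
14 | mixed ethyl carbonic anhydride of 13 | C=C(CC(=O)OC)C(=O)OC(=O)OCC | intermediate (not isolated)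
15 | methyl 3-(hydroxymethyl)but-3-enoate | C=C(CO)CC(=O)OC | intermediate
16 | methyl 3-(bromomethyl)but-3-enoate | C=C(CBr)CC(=O)OC | intermediate
17 | methyl (7S,10Z)-12-hydroxy-11-[(4-methoxybenzyloxy)methyl]-7-methyl-3-methylidene-7-(triethylsilyloxy)dodec-10-en-5-ynoate | COC(=O)CC(=C)CC#C[C@@](C)(O[Si](CC)(CC)CC)CC/C=C(\COCc1ccc(OC)cc1)CO | intermediate
18 | methyl (5Z,7S,10Z)-12-hydroxy-11-[(4-methoxybenzyloxy)methyl]-7-methyl-3-methylidene-7-(triethylsilyloxy)dodeca-5,10-dienoate | COC(=O)CC(=C)C/C=C\[C@@](C)(O[Si](CC)(CC)CC)CC/C=C(\COCc1ccc(OC)cc1)CO | intermediate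
19 | methyl (5Z,7S,10E)-11-formyl-12-(4-methoxybenzyloxy)-7-methyl-3-methylidene-7-(triethylsilyloxy)dodeca-5,10-dienoate | COC(=O)CC(=C)C/C=C\[C@@](C)(O[Si](CC)(CC)CC)CC/C=C(\COCc1ccc(OC)cc1)C=O | intermediate
20 | methyl (5Z,7S,10E,12S)-12-hydroxy-11-[(4-methoxybenzyloxy)methyl]-7-methyl-3-methylidene-7-(triethylsilyloxy)pentadeca-5,10,14-trienoate | COC(=O)CC(=C)C/C=C\[C@@](C)(O[Si](CC)(CC)CC)CC/C=C(\COCc1ccc(OC)cc1)[C@H](CC=C)O | intermediate
21 | methyl (5Z,7S,10E,12S)-12-hydroxy-11-[(4-methoxybenzyloxy)methyl]-7,15-dimethyl-3-methylidene-7-(triethylsilyloxy)hexadeca-5,10,14-trienoate | COC(=O)CC(=C)C/C=C\[C@@](C)(O[Si](CC)(CC)CC)CC/C=C(\COCc1ccc(OC)cc1)[C@H](CC=C(C)C)O | intermediate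
22 | (5Z,7S,10E,12S)-12-hydroxy-11-[(4-methoxybenzyloxy)methyl]-7,15-dimethyl-3-methylidene-7-(triethylsilyloxy)hexadeca-5,10,14-trienoic acid (seco acid) | OC(=O)CC(=C)C/C=C\[C@@](C)(O[Si](CC)(CC)CC)CC/C=C(\COCc1ccc(OC)cc1)[C@H](CC=C(C)C)O | intermediate
23 | (6Z,8S,11E,13S)-12-[(4-methoxybenzyloxy)methyl]-8-methyl-4-methylidene-13-(3-methylbut-2-enyl)-8-(triethylsilyloxy)oxacyclotrideca-6,11-dien-2-one (13-membered lactone, key-step precursor) | O=C1CC(=C)C/C=C\[C@@](C)(O[Si](CC)(CC)CC)CC/C=C(\COCc2ccc(OC)cc2)[C@H](CC=C(C)C)O1 | intermediate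
24 | (Z)-O-trimethylsilyl ketene acetal of lactone 23 (C9=C10, C1 cis to OSiMe3) | C[Si](C)(C)O/C1=C\C(=C)C/C=C\[C@@](C)(O[Si](CC)(CC)CC)CC/C=C(\COCc2ccc(OC)cc2)[C@H](CC=C(C)C)O1 | intermediate (not isolated)
25 | trimethylsilyl ester of acid 26 | C=C1C/C=C\[C@@](C)(O[Si](CC)(CC)CC)CC[C@H](/C(COCc2ccc(OC)cc2)=C/CC=C(C)C)[C@H]1C(=O)O[Si](C)(C)C | intermediate (not isolated)
26 | (1R,2S,5S,6Z)-2-[(2Z)-1-(4-methoxybenzyloxy)-6-methylhepta-2,5-dien-2-yl]-5-methyl-9-methylidene-5-(triethylsilyloxy)cyclonon-6-ene-1-carboxylic acid (8S,9R in the numbering used here; key-step product) | C=C1C/C=C\[C@@](C)(O[Si](CC)(CC)CC)CC[C@H](/C(COCc2ccc(OC)cc2)=C/CC=C(C)C)[C@H]1C(=O)O | intermediate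
27 | C10 primary alcohol from 26 (8S,9R; PMB ether and C5 silyl ether retained) | C=C1C/C=C\[C@@](C)(O[Si](CC)(CC)CC)CC[C@H](/C(COCc2ccc(OC)cc2)=C/CC=C(C)C)[C@H]1CO | intermediate
28 | diol with free C10 hydroxyl and free allylic CH2OH on C11 (8S,9R; C11=C12 Z) | C=C1C/C=C\[C@@](C)(O[Si](CC)(CC)CC)CC[C@H](/C(CO)=C/CC=C(C)C)[C@H]1CO | intermediate
29 | (11S,12R)-11,12-epoxy diol | C=C1C/C=C\[C@@](C)(O[Si](CC)(CC)CC)CC[C@H]([C@@]3(CO)O[C@@H]3CC=C(C)C)[C@H]1CO | intermediate (not isolated)
30 | (8S,9R,11R,12R)-oxolane diol (trans-fused oxolane; CH2OH and CH(OH)CH2CH=CMe2 on C11) | C=C1C/C=C\[C@@](C)(O[Si](CC)(CC)CC)CC[C@H]2[C@H]1CO[C@@]2([C@H](O)CC=C(C)C)CO | intermediate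
31 | stearate of the C11 CH2OH arm with free (12R)-hydroxyl | C=C1C/C=C\[C@@](C)(O[Si](CC)(CC)CC)CC[C@H]2[C@H]1CO[C@@]2([C@H](O)CC=C(C)C)COC(=O)CCCCCCCCCCCCCCCCC | intermediate
32 | C5 triethylsilyl ether of the target (E C12=C13 diene) | C=C1C/C=C\[C@@](C)(O[Si](CC)(CC)CC)CC[C@H]2[C@H]1CO[C@@]2(/C=C/C=C(C)C)COC(=O)CCCCCCCCCCCCCCCCC | intermediate
33 | CNP0274030.1 | C=C1C/C=C\[C@@](C)(O)CC[C@H]2[C@H]1CO[C@@]2(/C=C/C=C(C)C)COC(=O)CCCCCCCCCCCCCCCCC | target

Total step count: 23. Longest linear sequence: 21 steps (steps 1–7 and 10–23, from (S)-linalool); steps 8 and 9 make bromide 16.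

Steps most likely to fail

Step 17. What may go wrong: the macrocycle may impose the ketene acetal geometry or the transition-state shape of a crossed pairing (E acetal through the chair, or Z acetal through the boat), so that simple diastereoselection at C9 is lost and the 8,9-cis acid forms; C8 is not at risk. Fallback: C9 is then set by thermodynamic epimerisation after the rearrangement instead of by the transition state. It sets out from lactone 23: the rearrangement is run as in step 17 and, if it delivers the 8,9-cis acid F1, this is esterified with Me3SiCHN2 to the cis methyl ester F2. Brief equilibration α to the ester (NaOMe, MeOH, 0 °C) should favour the trans methyl ester F3, with both ring substituents pseudo-equatorial. Reduction of F3 with LiAlH4 returns to alcohol 27.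

Step 16. What may go wrong: the activated acyl intermediate of the β,γ-unsaturated acid may lose its acidic C9 proton (ketene formation, migration of the C1 methylene into conjugation), or intermolecular acylation may give oligomers. Fallback: the alcohol is activated instead of the acid. It sets out from enal 19: allylation with the enantiomeric borane gives the (12R)-homoallylic alcohol F4, cross-metathesis as in step 14 gives the (12R)-prenyl hydroxy ester F5, and LiOH gives the (12R)-seco acid F6. Mitsunobu macrolactonisation (PPh3, diisopropyl azodicarboxylate, toluene, high dilution, 0 °C) closes the ring by carboxylate attack with inversion at C12 and returns to lactone 23.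

Step 20. What may go wrong: poor facial selectivity if the face preferred by the tartrate reagent is mismatched with the C8 stereocentre, or slow epoxidation because the C12 substituent is cis to the CH2OH group. Fallback: the oxolane ring is closed by haloetherification, so that C11 is set by the ring-fusion centres instead of by a reagent and no epoxide is needed. It sets out from diol 28: N-iodosuccinimide (CH2Cl2, −20 °C) should give the iodo oxolane alcohol F7 by 5-exo attack of the C10 hydroxyl at C11 with iodine at C12. Stearoylation as in step 21 gives the iodo stearate F8, and E2 elimination with DBU (toluene, 60 °C) towards the allylic C13 hydrogens gives the diene and returns to silyl ether 32.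

Further compounds
F1 | step 17 | (8S,9S) C9-epimeric (cis) acid | C=C1C/C=C\[C@@](C)(O[Si](CC)(CC)CC)CC[C@H](/C(COCc2ccc(OC)cc2)=C/CC=C(C)C)[C@@H]1C(=O)O
F2 | step 17 | methyl ester of F1 (cis) | C=C1C/C=C\[C@@](C)(O[Si](CC)(CC)CC)CC[C@H](/C(COCc2ccc(OC)cc2)=C/CC=C(C)C)[C@@H]1C(=O)OC
F3 | step 17 | (8S,9R) trans methyl ester | C=C1C/C=C\[C@@](C)(O[Si](CC)(CC)CC)CC[C@H](/C(COCc2ccc(OC)cc2)=C/CC=C(C)C)[C@H]1C(=O)OC
F4 | step 16 | (12R)-homoallylic alcohol, C12 epimer of 20 | COC(=O)CC(=C)C/C=C\[C@@](C)(O[Si](CC)(CC)CC)CC/C=C(\COCc1ccc(OC)cc1)[C@@H](CC=C)O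
F5 | step 16 | (12R)-prenyl hydroxy ester, C12 epimer of 21 | COC(=O)CC(=C)C/C=C\[C@@](C)(O[Si](CC)(CC)CC)CC/C=C(\COCc1ccc(OC)cc1)[C@@H](CC=C(C)C)O
F6 | step 16 | (12R)-seco acid, C12 epimer of 22 | OC(=O)CC(=C)C/C=C\[C@@](C)(O[Si](CC)(CC)CC)CC/C=C(\COCc1ccc(OC)cc1)[C@@H](CC=C(C)C)O
F7 | step 20 | iodo oxolane alcohol (8S,9R,11R; iodine on C12, free CH2OH on C11) | C=C1C/C=C\[C@@](C)(O[Si](CC)(CC)CC)CC[C@H]2[C@H]1CO[C@@]2([C@H](I)CC=C(C)C)CO
F8 | step 20 | iodo stearate (stearate of F7) | C=C1C/C=C\[C@@](C)(O[Si](CC)(CC)CC)CC[C@H]2[C@H]1CO[C@@]2([C@H](I)CC=C(C)C)COC(=O)CCCCCCCCCCCCCCCCC
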